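**Strategy.** The target is the aldol self-condensation dimer of one aldehyde, so a single N-Boc 6-alkyl-2-methylpiperidin-3-ol is built and dimerised last. Each piperidine ring is disconnected at C2–C3 and C5–C6, the bonds that join its three-carbon segment C3–C4–C5 (carbinol carbon, two methylenes) to the nitrogen-bearing carbons C2 and C6. The key step treats 3-(methoxymethoxy)propyne as a 1,3-dianion for that segment: in one flask its oxygen-bearing propargylic carbon adds to an N-sulfinyl acetaldimine (C2, N1, methyl) and its acetylide carbon is acylated by a C13 N-methoxy-N-methylamide (C6, side chain). The acyclic ynone is folded into the ring by hydrogenation; C3 is then reset by oxidation and reduction.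

Key step: step 5

Remark on the chemistry: every piperidine is numbered N1, C2 (methyl), C3 (hydroxyl), C4, C5, C6 (chain); in this numbering both rings of the target are (2S,3S,6R), all-cis, and the enal is E.

Step 1
Reactants: 1 12-bromododecan-1-ol
Product: 2 [(12-bromododecyl)oxy](tert-butyl)diphenylsilane
Conditions: TBDPSCl, imidazole, CH2Cl2, rt
Reagents that add atoms: tert-butyl(chloro)diphenylsilane, CC(C)(C)[Si](Cl)(c1ccccc1)c1ccccc1
Why: O-silylation of the primary alcohol gives a silyl ether that should survive the Grignard, organolithium, acid and hydrogenation stages and is removed by fluoride in step 10.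

Step 2
Reactants: 2 [(12-bromododecyl)oxy](tert-butyl)diphenylsilane, 3 N-methoxy-N-methylcarbamoyl chloride
Product: 5 13-[(tert-butyldiphenylsilyl)oxy]-N-methoxy-N-methyltridecanamide, via Grignard reagent 4 (not isolated)
Conditions: Mg, THF, 40 °C; then 3, THF, −78 → 0 °C
Reagents that add atoms: none
Why: Grignard acylation by the carbamoyl chloride (nucleophilic acyl substitution) should stop at the N-methoxy-N-methylamide because its chelated tetrahedral adduct does not collapse at low temperature; the carbonyl carbon introduced here becomes C6.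

Step 3
Reactants: 6 prop-2-yn-1-ol
Product: 7 3-(methoxymethoxy)prop-1-yne
Conditions: MOMCl, i-Pr2NEt, CH2Cl2, 0 °C → rt
Reagents that add atoms: chloromethyl methyl ether, COCCl
Why: O-alkylation to the mixed acetal gives an ether that tolerates and assists propargylic metalation, adds no stereocenter and is cleaved by acid in step 6.

Step 4
Reactants: 8 2-methylpropane-2-sulfinamide (the enantiomer that delivers 2S in step 5), 9 acetaldehyde
Product: 10 (E)-N-ethylidene-2-methylpropane-2-sulfinamide
Conditions: MgSO4, PPTS (cat.), CH2Cl2, rt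
Reagents that add atoms: none
Why: acid-catalysed condensation (imine formation) should give the E-aldimine that supplies C2, its methyl group, the ring nitrogen and the chiral controller.

Step 5
Reactants: 7 3-(methoxymethoxy)prop-1-yne, 10 (E)-N-ethylidene-2-methylpropane-2-sulfinamide, 5 13-[(tert-butyldiphenylsilyl)oxy]-N-methoxy-N-methyltridecanamide
Product: 13 N-[(2S,3R)-18-[(tert-butyldiphenylsilyl)oxy]-3-(methoxymethoxy)-6-oxooctadec-4-yn-2-yl]-2-methylpropane-2-sulfinamide, via dimagnesiated propargyl ether 11 (not isolated), via magnesium acetylide adduct 12 (not isolated)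
Conditions: n-BuLi, then s-BuLi, TMEDA, THF, −78 °C; MgBr2·OEt2; 10, −78 → −30 °C; 5, −30 °C → rt; H2O
Reagents that add atoms: none
Why: Deprotonation of 7 at the acetylenic C–H and then at the propargylic C–H next to oxygen, followed by transmetalation, should give a 1,3-dimetalated three-carbon unit whose propargyl/allenyl carbon is the more reactive site and adds first to the C=N bond of 10 by SE2' (C2–C3), after which the surviving alkynylmagnesium carbon is acylated by 5 (C5–C6). Both events are known reaction types, the addition of α-alkoxy propargyl/allenyl metals to N-tert-butanesulfinyl aldimines and the alkynylation of N-methoxy-N-methylamides, and their ordering on one linchpin follows the behaviour of 1,3-dimetalated propynes. No ring is closed here; the step assembles the chain C2–C6 with nitrogen on C2, oxygen on C3 and the C6 carbonyl that step 6 closes. C2 is controlled by the sulfinyl group (with the appropriate enantiomer of the imine, attack on the Re face should give 2S), while C3 is expected anti to nitrogen from the cyclic SE2' geometry and is not relied on, because steps 8 and 9 reset it. The step needs site selectivity between the two carbanion centres and must avoid deprotonation of the imine methyl group; the higher reactivity of the allenylmagnesium site, the low basicity of magnesium reagents and the order of addition should secure both.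

Step 6
Reactants: 13 N-[(2S,3R)-18-[(tert-butyldiphenylsilyl)oxy]-3-(methoxymethoxy)-6-oxooctadec-4-yn-2-yl]-2-methylpropane-2-sulfinamide
Product: 16 (2S,3R,6R)-6-{12-[(tert-butyldiphenylsilyl)oxy]dodecyl}-2-methylpiperidin-3-ol, via saturated keto sulfinamide 14 (not isolated), via cyclic imine 15 (not isolated)
Conditions: H2, Pd/C, EtOAc, rt; HCl, MeOH, 40 °C, then evaporation; Et3N, H2, Pd/C, MeOH, rt
Reagents that add atoms: none
Why: heterogeneous hydrogenation saturates the ynone, acid methanolysis removes the sulfinyl and MOM groups, and the freed amine condenses with the C6 ketone (6-exo-trig, then dehydration) to a cyclic imine whose hydrogenation (reductive amination) should add hydrogen to the face opposite the C2 methyl group and set C6 cis to C2.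

Step 7
Reactants: 16 (2S,3R,6R)-6-{12-[(tert-butyldiphenylsilyl)oxy]dodecyl}-2-methylpiperidin-3-ol
Product: 17 tert-butyl (2S,3R,6R)-6-{12-[(tert-butyldiphenylsilyl)oxy]dodecyl}-3-hydroxy-2-methylpiperidine-1-carboxylate
Conditions: Boc2O, Et3N, MeOH, 50 °C
Reagents that add atoms: di-tert-butyl dicarbonate, CC(C)(C)OC(=O)OC(=O)OC(C)(C)C
Why: carbamate formation at the hindered secondary amine, which should react in preference to the secondary alcohol, masks nitrogen for the oxidation, hydride and aldol steps.

Step 8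
Reactants: 17 tert-butyl (2S,3R,6R)-6-{12-[(tert-butyldiphenylsilyl)oxy]dodecyl}-3-hydroxy-2-methylpiperidine-1-carboxylate
Product: 18 tert-butyl (2S,6R)-6-{12-[(tert-butyldiphenylsilyl)oxy]dodecyl}-2-methyl-3-oxopiperidine-1-carboxylate
Conditions: DMP, CH2Cl2, rt
Reagents that add atoms: none
Why: Dess–Martin oxidation of the secondary alcohol erases C3, so either C3 configuration from step 5 converges on one ketone, and the cis-2,6 arrangement, the preferred one for an N-acyl piperidine, should be kept.

Step 9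
Reactants: 18 tert-butyl (2S,6R)-6-{12-[(tert-butyldiphenylsilyl)oxy]dodecyl}-2-methyl-3-oxopiperidine-1-carboxylate
Product: 19 tert-butyl (2S,3S,6R)-6-{12-[(tert-butyldiphenylsilyl)oxy]dodecyl}-3-hydroxy-2-methylpiperidine-1-carboxylate
Conditions: LiBH(s-Bu)3, THF, −78 °C; H2O
Reagents that add atoms: none
Why: diastereoselective hydride reduction of the ketone: allylic 1,3-strain to the carbamate holds the C2 methyl group axial, where it shields its own face of the neighbouring carbonyl, so the bulky borohydride should attack anti to it and place the C3 hydroxyl cis to the methyl group (3S).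

Step 10
Reactants: 19 tert-butyl (2S,3S,6R)-6-{12-[(tert-butyldiphenylsilyl)oxy]dodecyl}-3-hydroxy-2-methylpiperidine-1-carboxylate
Product: 20 tert-butyl (2S,3S,6R)-3-hydroxy-6-(12-hydroxydodecyl)-2-methylpiperidine-1-carboxylate
Conditions: TBAF, THF, rt
Reagents that add atoms: none
Why: fluoride-induced desilylation should free the primary alcohol without touching the carbamate.

Step 11
Reactants: 20 tert-butyl (2S,3S,6R)-3-hydroxy-6-(12-hydroxydodecyl)-2-methylpiperidine-1-carboxylate
Product: 21 tert-butyl (2S,3S,6R)-3-hydroxy-2-methyl-6-(12-oxododecyl)piperidine-1-carboxylate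
Conditions: TEMPO (cat.), PhI(OAc)2, CH2Cl2, rt
Reagents that add atoms: none
Why: oxoammonium-mediated oxidation should select the unhindered primary alcohol over the hindered secondary one and stop at the aldehyde.

Step 12
Reactants: 21 tert-butyl (2S,3S,6R)-3-hydroxy-2-methyl-6-(12-oxododecyl)piperidine-1-carboxylate (two molecules)
Product: 22 (2E)-2-{10-[(2R,5S,6S)-1-(tert-butoxycarbonyl)-5-hydroxy-6-methylpiperidin-2-yl]decyl}-14-[(2R,5S,6S)-1-(tert-butoxycarbonyl)-5-hydroxy-6-methylpiperidin-2-yl]tetradec-2-enal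
Conditions: pyrrolidine (cat.), PhCO2H (cat.), toluene, 50 °C
Reagents that add atoms: none
Why: enamine-catalysed aldol self-condensation, in which the enamine of one aldehyde adds to a second and the aldol dehydrates to the conjugated 2-alkyl-2-enal, should give the E isomer (chain trans to the formyl group) as the thermodynamic product.

Step 13
Reactants: 22 (2E)-2-{10-[(2R,5S,6S)-1-(tert-butoxycarbonyl)-5-hydroxy-6-methylpiperidin-2-yl]decyl}-14-[(2R,5S,6S)-1-(tert-butoxycarbonyl)-5-hydroxy-6-methylpiperidin-2-yl]tetradec-2-enal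
Product: 23 (2E)-2-{10-[(2R,5S,6S)-5-hydroxy-6-methylpiperidin-2-yl]decyl}-14-[(2R,5S,6S)-5-hydroxy-6-methylpiperidin-2-yl]tetradec-2-enal (CNP0177491.1)
Conditions: TFA, CH2Cl2, 0 °C; aq NaHCO3
Reagents that add atoms: none
Why: acidolysis of both tert-butyl carbamates should leave the enal, the hydroxyl groups and all six stereocenters untouched and give the free bis-piperidine after neutralisation.

**Compound list**

1 | 12-bromododecan-1-ol | OCCCCCCCCCCCCBr | starting material
2 | [(12-bromododecyl)oxy](tert-butyl)diphenylsilane | CC(C)(C)[Si](OCCCCCCCCCCCCBr)(c1ccccc1)c1ccccc1 | intermediate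
3 | N-methoxy-N-methylcarbamoyl chloride | CON(C)C(Cl)=O | starting material
4 | {12-[(tert-butyldiphenylsilyl)oxy]dodecyl}magnesium bromide | CC(C)(C)[Si](OCCCCCCCCCCCC[Mg]Br)(c1ccccc1)c1ccccc1 | intermediate
5 | 13-[(tert-butyldiphenylsilyl)oxy]-N-methoxy-N-methyltridecanamide | CON(C)C(=O)CCCCCCCCCCCCO[Si](c1ccccc1)(c1ccccc1)C(C)(C)C | intermediate
6 | prop-2-yn-1-ol | C#CCO | starting material
7 | 3-(methoxymethoxy)prop-1-yne | C#CCOCOC | intermediate
8 | 2-methylpropane-2-sulfinamide (one enantiomer; sulfur drawn without its configuration here and in 10 and 12–14) | CC(C)(C)S(=O)N | starting material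
9 | acetaldehyde | CC=O | starting material
10 | (E)-N-ethylidene-2-methylpropane-2-sulfinamide | CC(C)(C)S(=O)/N=C/C | intermediate
11 | 1,3-bis(bromomagnesio)-3-(methoxymethoxy)prop-1-yne (propargyl/allenyl metallotropic species, labile at C3) | COCOC([Mg]Br)C#C[Mg]Br | intermediate
12 | N,C-bis(bromomagnesium) salt of N-[(2S,3R)-3-(methoxymethoxy)pent-4-yn-2-yl]-2-methylpropane-2-sulfinamide | C[C@H](N([Mg]Br)S(=O)C(C)(C)C)[C@H](OCOC)C#C[Mg]Br | intermediate
13 | N-[(2S,3R)-18-[(tert-butyldiphenylsilyl)oxy]-3-(methoxymethoxy)-6-oxooctadec-4-yn-2-yl]-2-methylpropane-2-sulfinamide | C[C@H](NS(=O)C(C)(C)C)[C@H](OCOC)C#CC(=O)CCCCCCCCCCCCO[Si](c1ccccc1)(c1ccccc1)C(C)(C)C | intermediate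
14 | N-[(2S,3R)-18-[(tert-butyldiphenylsilyl)oxy]-3-(methoxymethoxy)-6-oxooctadecan-2-yl]-2-methylpropane-2-sulfinamide | C[C@H](NS(=O)C(C)(C)C)[C@H](OCOC)CCC(=O)CCCCCCCCCCCCO[Si](c1ccccc1)(c1ccccc1)C(C)(C)C | intermediate
15 | (2S,3R)-6-{12-[(tert-butyldiphenylsilyl)oxy]dodecyl}-2-methyl-2,3,4,5-tetrahydropyridin-3-ol | C[C@@H]1N=C(CCCCCCCCCCCCO[Si](c2ccccc2)(c2ccccc2)C(C)(C)C)CC[C@H]1O | intermediate
16 | (2S,3R,6R)-6-{12-[(tert-butyldiphenylsilyl)oxy]dodecyl}-2-methylpiperidin-3-ol | C[C@@H]1N[C@H](CCCCCCCCCCCCO[Si](c2ccccc2)(c2ccccc2)C(C)(C)C)CC[C@H]1O | intermediate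
17 | tert-butyl (2S,3R,6R)-6-{12-[(tert-butyldiphenylsilyl)oxy]dodecyl}-3-hydroxy-2-methylpiperidine-1-carboxylate | C[C@@H]1N(C(=O)OC(C)(C)C)[C@H](CCCCCCCCCCCCO[Si](c2ccccc2)(c2ccccc2)C(C)(C)C)CC[C@H]1O | intermediate
18 | tert-butyl (2S,6R)-6-{12-[(tert-butyldiphenylsilyl)oxy]dodecyl}-2-methyl-3-oxopiperidine-1-carboxylate | C[C@@H]1N(C(=O)OC(C)(C)C)[C@H](CCCCCCCCCCCCO[Si](c2ccccc2)(c2ccccc2)C(C)(C)C)CCC1=O | intermediate
19 | tert-butyl (2S,3S,6R)-6-{12-[(tert-butyldiphenylsilyl)oxy]dodecyl}-3-hydroxy-2-methylpiperidine-1-carboxylate | C[C@@H]1N(C(=O)OC(C)(C)C)[C@H](CCCCCCCCCCCCO[Si](c2ccccc2)(c2ccccc2)C(C)(C)C)CC[C@@H]1O | intermediate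
20 | tert-butyl (2S,3S,6R)-3-hydroxy-6-(12-hydroxydodecyl)-2-methylpiperidine-1-carboxylate | C[C@@H]1N(C(=O)OC(C)(C)C)[C@H](CCCCCCCCCCCCO)CC[C@@H]1O | intermediate
21 | tert-butyl (2S,3S,6R)-3-hydroxy-2-methyl-6-(12-oxododecyl)piperidine-1-carboxylate | C[C@@H]1N(C(=O)OC(C)(C)C)[C@H](CCCCCCCCCCCC=O)CC[C@@H]1O | intermediate
22 | (2E)-2-{10-[(2R,5S,6S)-1-(tert-butoxycarbonyl)-5-hydroxy-6-methylpiperidin-2-yl]decyl}-14-[(2R,5S,6S)-1-(tert-butoxycarbonyl)-5-hydroxy-6-methylpiperidin-2-yl]tetradec-2-enal | C[C@@H]1N(C(=O)OC(C)(C)C)[C@H](CCCCCCCCCCC/C=C(/C=O)CCCCCCCCCC[C@@H]2CC[C@H](O)[C@H](C)N2C(=O)OC(C)(C)C)CC[C@@H]1O | intermediate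
23 | (2E)-2-{10-[(2R,5S,6S)-5-hydroxy-6-methylpiperidin-2-yl]decyl}-14-[(2R,5S,6S)-5-hydroxy-6-methylpiperidin-2-yl]tetradec-2-enal (CNP0177491.1) | C[C@@H]1N[C@H](CCCCCCCCCCC/C=C(/C=O)CCCCCCCCCC[C@@H]2CC[C@H](O)[C@H](C)N2)CC[C@@H]1O | target

**Step count and risks**

Total step count: 13. Longest linear sequence: 11 steps (1, 2, 5, 6, 7, 8, 9, 10, 11, 12, 13).

Step 5. The two carbanion centres of 11 may not react in the intended order, the imine may be deprotonated at its methyl group, or facial control at C2 may erode because the propargyl/allenyl reagent is stereogenic and labile. The fallback sets out from 7, the (R,E)-imine F9 (made by condensing (R)-2-methylpropane-2-sulfinamide with 9) and 5 and comes back at 16; it uses the linchpin one end at a time. C-Silylation of 7 (n-BuLi, Me3SiCl) should give [3-(methoxymethoxy)prop-1-yn-1-yl]trimethylsilane F1. Propargylic lithiation (s-BuLi) and transmetalation with ZnBr2 give the racemic allenylzinc bromide F2, taken in excess so that imine F9 consumes its matching enantiomer through a cyclic SE2' transition state. Aqueous work-up should then give the anti adduct (R)-N-[(2S,3R)-3-(methoxymethoxy)-5-(trimethylsilyl)pent-4-yn-2-yl]-2-methylpropane-2-sulfinamide F3. K2CO3 in MeOH removes the silyl group to give the terminal alkyne (R)-N-[(2S,3R)-3-(methoxymethoxy)pent-4-yn-2-yl]-2-methylpropane-2-sulfinamide F4. Its N,C-dilithio salt F5 (n-BuLi, two equivalents) is acylated by 5 to give the ynone F10, which the conditions of step 6 convert into 16.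

Step 9. Hydride delivery may lose facial selectivity if the ring populates a conformer with an equatorial C2 methyl group, and ketone 18 may enolise toward C2. The fallback sets out from 17 and comes back at 19 without passing through the ketone. A Mitsunobu reaction of 17 with 4-nitrobenzoic acid (PPh3, DIAD, THF) should invert C3 by SN2 displacement and give tert-butyl (2S,3S,6R)-6-{12-[(tert-butyldiphenylsilyl)oxy]dodecyl}-2-methyl-3-[(4-nitrobenzoyl)oxy]piperidine-1-carboxylate F6. Methanolysis of the ester (K2CO3, MeOH) then gives 19.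

Step 12. The product enal may re-enter the condensation and give oligomers, or dehydration of the aldol may stay incomplete. The fallback sets out from 21 and comes back at 22; it differentiates the two halves and joins them by olefin cross-metathesis. One portion of 21 is α-methylenated (aqueous CH2O, pyrrolidine, propionic acid) to tert-butyl (2S,3S,6R)-6-(11-formyldodec-11-en-1-yl)-3-hydroxy-2-methylpiperidine-1-carboxylate F7. A second portion is converted by Wittig methylenation (Ph3P=CH2, THF) into tert-butyl (2S,3S,6R)-3-hydroxy-2-methyl-6-(tridec-12-en-1-yl)piperidine-1-carboxylate F8. Cross-metathesis of F7 with F8 (second-generation Grubbs catalyst, CH2Cl2, 40 °C) with loss of ethene should give the E-trisubstituted enal 22.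

Further compounds
F1 | step 5 | [3-(methoxymethoxy)prop-1-yn-1-yl]trimethylsilane | COCOCC#C[Si](C)(C)C
F2 | step 5 | bromo[3-(methoxymethoxy)-1-(trimethylsilyl)propa-1,2-dien-1-yl]zinc | COCOC=C=C([Zn]Br)[Si](C)(C)C
F3 | step 5 | (R)-N-[(2S,3R)-3-(methoxymethoxy)-5-(trimethylsilyl)pent-4-yn-2-yl]-2-methylpropane-2-sulfinamide | C[C@H](N[S@](=O)C(C)(C)C)[C@H](OCOC)C#C[Si](C)(C)C
F4 | step 5 | (R)-N-[(2S,3R)-3-(methoxymethoxy)pent-4-yn-2-yl]-2-methylpropane-2-sulfinamide | C[C@H](N[S@](=O)C(C)(C)C)[C@H](OCOC)C#C
F5 | step 5 | N,C-dilithio salt of (R)-N-[(2S,3R)-3-(methoxymethoxy)pent-4-yn-2-yl]-2-methylpropane-2-sulfinamide | C[C@H](N([Li])[S@](=O)C(C)(C)C)[C@H](OCOC)C#C[Li]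
F6 | step 9 | tert-butyl (2S,3S,6R)-6-{12-[(tert-butyldiphenylsilyl)oxy]dodecyl}-2-methyl-3-[(4-nitrobenzoyl)oxy]piperidine-1-carboxylate | C[C@@H]1N(C(=O)OC(C)(C)C)[C@H](CCCCCCCCCCCCO[Si](c2ccccc2)(c2ccccc2)C(C)(C)C)CC[C@@H]1OC(=O)c1ccc(cc1)[N+](=O)[O-]
F7 | step 12 | tert-butyl (2S,3S,6R)-6-(11-formyldodec-11-en-1-yl)-3-hydroxy-2-methylpiperidine-1-carboxylate | C[C@@H]1N(C(=O)OC(C)(C)C)[C@H](CCCCCCCCCCC(=C)C=O)CC[C@@H]1O
F8 | step 12 | tert-butyl (2S,3S,6R)-3-hydroxy-2-methyl-6-(tridec-12-en-1-yl)piperidine-1-carboxylate | C[C@@H]1N(C(=O)OC(C)(C)C)[C@H](CCCCCCCCCCCC=C)CC[C@@H]1O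
F9 | step 5 | (R,E)-N-ethylidene-2-methylpropane-2-sulfinamide | CC(C)(C)[S@@](=O)/N=C/C
F10 | step 5 | (R)-N-[(2S,3R)-18-[(tert-butyldiphenylsilyl)oxy]-3-(methoxymethoxy)-6-oxooctadec-4-yn-2-yl]-2-methylpropane-2-sulfinamide | C[C@H](N[S@](=O)C(C)(C)C)[C@H](OCOC)C#CC(=O)CCCCCCCCCCCCO[Si](c1ccccc1)(c1ccccc1)C(C)(C)C
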